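**Retrosynthetic overview**
- The target comes from its 4'-O-silyl ether by fluoride cleavage. Ring B is bought as the aldehyde.
- Rings C and A are cut in one move. Ring A is cut at C4a–C5 and C7–C8, which releases methylmalonyl dichloride as C5–C6(Me)–C7. Ring C is cut at O1–C8a and C2–C3, which releases the aldehyde C=O as the 2π partner.
- What remains is one acyclic C10 piece, the 1,3-bis(silyl enol ether) of 8-methylnon-7-ene-2,4-dione. It carries C3–C4–C4a–C8a–C8 and the prenyl group, so the 6-Me/8-prenyl pattern and the O1–C8a bond are fixed by connectivity.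
- The diketone comes from sulcatone and ethyl acetate by a Claisen condensation.
- Forward ring order: ring C forms first in an asymmetric hetero-Diels–Alder reaction that sets C2. Ring A follows in the same flask by double C-acylation and aromatisation.

Assumption: all four carbon building blocks are catalogue chemicals, and the (S,S)-catalyst is taken to give the 2S series (if the sense is opposite, the (R,R)-antipode is used).

**Step 1**
Reactants: 1 6-methylhept-5-en-2-one (sulcatone); 2 ethyl acetate
Product: 3 8-methylnon-7-ene-2,4-dione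
Conditions: NaH (2.2 equiv), 2 (2 equiv), THF, reflux; aq HCl
Reagents that add atoms: none
Why: Crossed Claisen condensation in which the methyl ketone is acylated at its unhindered CH3 terminus, irreversible formation of the β-diketonate drives the reaction, and the trisubstituted alkene is inert.

**Step 2**
Reactants: 3 8-methylnon-7-ene-2,4-dione
Product: 5 (3Z)-8-methyl-2,4-bis(trimethylsilyloxy)nona-1,3,7-triene, via monosilyl enol ether 4 (not isolated)
Conditions: LDA (1.05 equiv), THF, −78 °C, TMSCl, to 0 °C; LDA (1.15 equiv), −78 °C, TMSCl; pentane, filter, Kugelrohr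
Reagents that add atoms: chlorotrimethylsilane, C[Si](C)(C)Cl
Why: Chan-type 1,3-bis(silyl enol ether) synthesis in which O-silylation of the lithium diketonate gives the fluxional (Z)-β-silyloxy enone, kinetic LDA deprotonation occurs at the unhindered terminal CH3 (the same preference as in Hauser-type β-diketone dianion formation), and the new enolate is then O-silylated.

**Step 3**
Reactants: 5 (3Z)-8-methyl-2,4-bis(trimethylsilyloxy)nona-1,3,7-triene; 6 4-(tert-butyldimethylsilyloxy)benzaldehyde; 7 methylmalonyl dichloride (2-methylpropanedioyl dichloride)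
Product: 10 (2S)-5,7-dihydroxy-2-(4-hydroxyphenyl)-6-methyl-8-(3-methylbut-2-en-1-yl)chroman-4-one (6-methyl-8-prenylnaringenin), via hetero-Diels–Alder adduct 8 (not isolated), via 4'-O-TBS flavanone 9 (not isolated)
Conditions: (S,S)-(salen)Cr(III)BF4 (5 mol %), 4 Å MS, TBME, −30 °C; then 7 (1.1 equiv), 2,6-di-tert-butyl-4-methylpyridine (DTBMP, 2.2 equiv), CH2Cl2, −78 to 0 °C, DMAP (10 mol %); then KHF2, MeOH, rt
Reagents that add atoms: none
Why: Proposed new method: the chiral Cr(III)–salen Lewis acid steers a concerted Si-face hetero-Diels–Alder addition of the Chan/Danishefsky-type diene 5 to aldehyde 6, which closes ring C and sets C2 as S (the C6 ketal centre is lost later); the unhydrolysed adduct 8 is both a silyl enol ether (pyran C5) and a masked enol ether with an α-CH2 (pyran C6), so the 1,3-bis-electrophile 7 C-acylates it twice, by acylation at C5, loss of Me3SiO– (which ends as Me3SiOSiMe3), vinylogous enolisation of the side-chain CH2 towards the O–H···O=C4 chelated dienol, closure on the second COCl (or 6π-electrocyclisation of its ketene) and irreversible tautomerisation to phloroglucinol ring A, while DMAP and chloride return O-acyl isomers to the productive path; the closest known reactions are the Jacobsen-type asymmetric hetero-Diels–Alder reaction, the Effenberger α,α'-annulation of enol ethers with malonyl dichlorides and the closing electrocyclisation of the Danheiser benzannulation; only hindered or catalytic pyridine bases and slightly acidic KHF2 are present, so the C2–O bond is not opened.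

**Compound list**
1 | 6-methylhept-5-en-2-one (sulcatone) | CC(=O)CCC=C(C)C | starting material
2 | ethyl acetate | CCOC(C)=O | starting material
3 | 8-methylnon-7-ene-2,4-dione | CC(=O)CC(=O)CCC=C(C)C | intermediate
4 | (3Z)-8-methyl-4-(trimethylsilyloxy)nona-3,7-dien-2-one (fluxional with its O-silyl tautomer) | CC(=O)/C=C(\O[Si](C)(C)C)CCC=C(C)C | intermediate
5 | (3Z)-8-methyl-2,4-bis(trimethylsilyloxy)nona-1,3,7-triene | C=C(O[Si](C)(C)C)/C=C(\O[Si](C)(C)C)CCC=C(C)C | intermediate
6 | 4-(tert-butyldimethylsilyloxy)benzaldehyde | O=Cc1ccc(O[Si](C)(C)C(C)(C)C)cc1 | starting material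
7 | methylmalonyl dichloride | CC(C(=O)Cl)C(=O)Cl | starting material
8 | (2S)-2-[4-(tert-butyldimethylsilyloxy)phenyl]-6-(4-methylpent-3-en-1-yl)-4,6-bis(trimethylsilyloxy)-3,6-dihydro-2H-pyran (C6 epimers, centre lost later) | CC(C)=CCCC1(O[Si](C)(C)C)C=C(O[Si](C)(C)C)C[C@@H](c2ccc(O[Si](C)(C)C(C)(C)C)cc2)O1 | intermediate
9 | (2S)-2-[4-(tert-butyldimethylsilyloxy)phenyl]-5,7-dihydroxy-6-methyl-8-(3-methylbut-2-en-1-yl)chroman-4-one | CC(C)=CCc1c(O)c(C)c(O)c2c1O[C@H](c1ccc(O[Si](C)(C)C(C)(C)C)cc1)CC2=O | intermediate
10 | (2S)-6-methyl-8-prenylnaringenin | CC(C)=CCc1c(O)c(C)c(O)c2c1O[C@H](c1ccc(O)cc1)CC2=O | target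

Total step count: 3. Longest linear sequence: 3.

**Steps most likely to fail**

Step 3 is the highest risk.
- After the first acylation, the C4 carbonyl oxygen can close on the second COCl to give a fused α-pyrone instead of ring A.
- Chloride can cleave the benzylic C2–O bond of cationic intermediates.
- The 4,4-disubstituted diene terminus may lower the ee. An ee of 85–90 % would be raised by recrystallising 10.

Fallback: give up the interception and set the stereocentre last, starting from 3. Terminal formylation (LDA 2.2 equiv, HCO2Et) and acid cyclodehydration give 2-(4-methylpent-3-en-1-yl)-4H-pyran-4-one F1. This compound has no stereocentre and no α'-protons. Its side-chain CH2 is therefore deprotonated cleanly (LiHMDS) and acylated with tert-butyl 3-chloro-2-methyl-3-oxopropanoate to give tert-butyl 2,7-dimethyl-3-oxo-4-(4-oxo-4H-pyran-2-yl)oct-6-enoate F2. In refluxing toluene the tert-butyl β-keto ester becomes the acylketene, which closes by 6π-electrocyclisation to 5,7-dihydroxy-6-methyl-8-(3-methylbut-2-en-1-yl)-4H-chromen-4-one F3. Rh(I)/chiral diene-catalysed asymmetric 1,4-addition of [4-(tert-butyldimethylsilyloxy)phenyl]boronic acid to F3 comes back to the route at 9.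

Step 2 can fail in regioselectivity. The second deprotonation may also occur at the CH2 next to the homoprenyl chain, and C-silylation is possible.

Fallback: remove the regiochemical question and install the prenyl group last, starting from 6 and 7. Pentane-2,4-dione is silylated in the same way to the symmetrical-precursor diene (3Z)-2,4-bis(trimethylsilyloxy)penta-1,3-diene F4. The same one-flask sequence, stopped before the KHF2 stage, passes through (2S)-2-[4-(tert-butyldimethylsilyloxy)phenyl]-6-methyl-4,6-bis(trimethylsilyloxy)-3,6-dihydro-2H-pyran F5. It gives (2S)-2-[4-(tert-butyldimethylsilyloxy)phenyl]-5,7-dihydroxy-6-methylchroman-4-one F6. C8 is the only free position on ring A of F6. Friedel–Crafts prenylation with 2-methylbut-3-en-2-ol and BF3·OEt2 in dioxane, an acidic medium that does not open the C-ring, comes back to the route at 9.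

Step 1 can suffer from self-condensation of ethyl acetate, aldol self-condensation of 1 and some acylation at the CH2.

Fallback: replace the acylation by aldol addition and oxidation, starting from 1. The kinetic lithium enolate (LDA, −78 °C) adds to acetaldehyde to give 2-hydroxy-8-methylnon-7-en-4-one F7. Dess–Martin oxidation of F7 comes back to the route at 3.

**Further compounds**
F1 | step 3 | 2-(4-methylpent-3-en-1-yl)-4H-pyran-4-one | O=c1ccoc(CCC=C(C)C)c1
F2 | step 3 | tert-butyl 2,7-dimethyl-3-oxo-4-(4-oxo-4H-pyran-2-yl)oct-6-enoate (diastereomer mixture) | CC(C)=CCC(C(=O)C(C)C(=O)OC(C)(C)C)c1cc(=O)cco1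
F3 | step 3 | 5,7-dihydroxy-6-methyl-8-(3-methylbut-2-en-1-yl)-4H-chromen-4-one | CC(C)=CCc1c(O)c(C)c(O)c2c(=O)ccoc12
F4 | step 2 | (3Z)-2,4-bis(trimethylsilyloxy)penta-1,3-diene | C=C(O[Si](C)(C)C)/C=C(\O[Si](C)(C)C)C
F5 | step 2 | (2S)-2-[4-(tert-butyldimethylsilyloxy)phenyl]-6-methyl-4,6-bis(trimethylsilyloxy)-3,6-dihydro-2H-pyran (C6 epimers) | CC1(O[Si](C)(C)C)C=C(O[Si](C)(C)C)C[C@@H](c2ccc(O[Si](C)(C)C(C)(C)C)cc2)O1
F6 | step 2 | (2S)-2-[4-(tert-butyldimethylsilyloxy)phenyl]-5,7-dihydroxy-6-methylchroman-4-one | Cc1c(O)cc2c(c1O)C(=O)C[C@@H](c1ccc(O[Si](C)(C)C(C)(C)C)cc1)O2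
F7 | step 1 | 2-hydroxy-8-methylnon-7-en-4-one (racemic) | CC(O)CC(=O)CCC=C(C)C
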